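**Plan**

- Numbering follows the briarane skeleton: ring A = C1, C10–C14; ten-membered ring = C1–C10; lactone = O–C7–C8–C17–C19(=O); C15 = methyl on C1, C16 = chloromethyl carbon, C20 = epoxide CH2.
- Cuts: the C11/C20 epoxide oxygen and C16–Cl (last), then C8–C9 (opens the ten-membered ring to a C9 aldehyde tethered to a tetronate), then C4–C5 (B-alkyl Suzuki), giving ring A fragment 21 and iodo-tetronate 35.
- Enabling feature: the lactone ring O–C7–C8–C17–C19 is a dihydrotetronate whose β-carbon C8 carries oxygen and is bonded to the carbinol carbon C9, so a C9 ketyl can add to C8 of the parent tetronate and the C17 enolate is protonated.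
- Forward: ring A by Diels–Alder (C1–C14 and C10–C11), then its C12–C14 oxygens, the C11=C20 methylene and the C2 branch; tetronate from the chiral pool; Suzuki union; SmI2 closure of the ten-membered ring; acetylation, deprotection, chloride, epoxide.
- Stereochemistry: C1/C10 from the (E)-enal and a chiral diol catalyst; C13/C14 by OsO4 anti to the axial C15 methyl; C12 by hydride anti to the acetonide; C2 by chelation-controlled vinyl addition; C7 from (R)-glyceraldehyde acetonide; C5=C6 geometry from trans-hydroalumination; C8, C9 and C17 in the key step; C11 by hydroxyl-directed epoxidation.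

Key step: step 26

The enantiomer of the diol catalyst of step 2 is chosen to give the (4S,5S)-enone 7.

**Route**

Step 1
Reactants: 1 (tert-butyldiphenylsilyloxy)acetaldehyde; 2 2-(triphenylphosphoranylidene)propanal
Product: 3 (E)-4-(tert-butyldiphenylsilyloxy)-2-methylbut-2-enal
Conditions: toluene, 80 °C
Reagents that add atoms: none
Why: Wittig olefination with a stabilised formyl ylide should give the trisubstituted (E)-enal (C2 formyl trans to C9) and sets no stereocentre.

Step 2
Reactants: 3 (E)-enal; 4 (E)-3-(tert-butyldimethylsilyloxy)-N,N-dimethylbuta-1,3-dien-1-amine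
Product: 7 (4S,5S)-5-[(tert-butyldiphenylsilyloxy)methyl]-4-(hydroxymethyl)-4-methylcyclohex-2-en-1-one, via cycloadduct aldehyde 5 (not isolated), via amino alcohol 6 (not isolated)
Conditions: 1-naphthyl-TADDOL (20 mol %, the enantiomer that gives the drawn configuration), toluene, −78 °C; LiAlH4, Et2O, −78 °C to rt; 0.1 M HCl, THF, 0 °C
Reagents that add atoms: none
Why: Hydrogen-bond-catalysed Diels–Alder reaction of a 1-amino-3-siloxydiene with an α-substituted enal, in which the nucleophilic diene terminus C11 bonds to C10 and C14 to C1, the (E)-geometry of 3 fixes C9 trans to C2 and the chiral diol sets the absolute configuration at C1 and C10, followed by hydride reduction of the aldehyde and acid-induced hydrolysis and β-elimination of dimethylamine to the enone.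

Step 3
Reactants: 7 enone alcohol
Product: 8 C2 tert-butyldimethylsilyl ether of 7
Conditions: TBSCl, imidazole, DMF, rt
Reagents that add atoms: tert-butyldimethylsilyl chloride, CC(C)(C)[Si](C)(C)Cl
Why: Silylation of the primary neopentyl alcohol masks C2 while ring A is oxidised and touches no stereocentre.

Step 4
Reactants: 8 silyl ether enone
Product: 9 cis-13,14-diol ketone (both hydroxyls cis to the C2 branch, trans to C15)
Conditions: OsO4 (5 mol %), N-methylmorpholine N-oxide, citric acid, acetone/H2O, rt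
Reagents that add atoms: N-methylmorpholine N-oxide, C[N+]1([O-])CCOCC1; water, O (both oxygens relayed by catalytic OsO4, O=[Os](=O)(=O)=O)
Why: Upjohn dihydroxylation of the enone C13=C14 bond should occur anti to the pseudoaxial C15 methyl on the adjacent quaternary C1, which places both new hydroxyls cis to the C2 branch.

Step 5
Reactants: 9 diol ketone
Product: 10 13,14-acetonide ketone
Conditions: 2,2-dimethoxypropane, PPTS, acetone, rt
Reagents that add atoms: 2,2-dimethoxypropane, COC(C)(C)OC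
Why: Acid-catalysed transketalisation closes the cis-fused dioxolane on the cis-diol without touching a stereocentre.

Step 6
Reactants: 10 acetonide ketone
Product: 14 C11-methylene C12-ketone, via lithium enolate 11 (not isolated), via Mannich base 12 (not isolated), via ammonium iodide 13 (not isolated)
Conditions: LiN(i-Pr)2, THF, −78 °C; CH2=NMe2+ I−, −78 °C to rt; MeI, CH2Cl2, rt; DBU, rt
Reagents that add atoms: N,N-dimethylmethyleneiminium iodide, C=[N+](C)C.[I-]
Why: Kinetic deprotonation at C11, the only methylene α to the ketone, then Mannich reaction, quaternisation and E1cB elimination (α-methylenation) install C20, and the transient C11 centre is lost again.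

Step 7
Reactants: 14 methylene ketone
Product: 15 C12 allylic alcohol (hydroxyl cis to the acetonide oxygens)
Conditions: NaBH4, CeCl3·7H2O, MeOH, −78 °C
Reagents that add atoms: none
Why: Luche 1,2-reduction, in which the axial C14 oxygen of the cis-fused dioxolane blocks axial attack, so hydride enters from the face opposite the acetonide and the C12 hydroxyl ends up all-cis with O13 and O14.

Step 8
Reactants: 15 allylic alcohol
Product: 16 C12 4-methoxybenzyl ether
Conditions: NaH, 4-methoxybenzyl chloride, Bu4NI (cat.), DMF, 0 °C to rt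
Reagents that add atoms: 4-methoxybenzyl chloride, COc1ccc(CCl)cc1
Why: Williamson etherification protects the hydroxyl that must be free only at the end and touches no stereocentre.

Step 9
Reactants: 16 bis-silyl ether
Product: 17 C2 primary alcohol
Conditions: HF·pyridine, pyridine, THF, 0 °C
Reagents that add atoms: none
Why: Selective desilylation, since buffered HF·pyridine cleaves the primary tert-butyldimethylsilyl ether much faster than the tert-butyldiphenylsilyl ether at C9.

Step 10
Reactants: 17 primary alcohol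
Product: 18 C2 aldehyde
Conditions: Dess–Martin periodinane, NaHCO3, CH2Cl2, rt
Reagents that add atoms: none
Why: Dess–Martin oxidation gives a neopentyl aldehyde that has no α-hydrogen and so cannot epimerise.

Step 11
Reactants: 18 aldehyde
Product: 19 (2S)-vinyl carbinol
Conditions: MgBr2·OEt2, CH2Cl2, −78 °C; CH2=CHMgBr, THF, −78 °C
Reagents that add atoms: vinylmagnesium bromide, C=C[Mg]Br
Why: Chelation-controlled (Cram chelate) Grignard addition, in which magnesium bridges the aldehyde oxygen and the axial C14 acetonide oxygen and the vinyl group enters from the C15 methyl side, anti to C10, to set (2S).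

Step 12
Reactants: 19 vinyl carbinol acetonide
Product: 20 2,13,14-triol
Conditions: AcOH/H2O/THF (3:1:1), 50 °C
Reagents that add atoms: none
Why: Mild acid hydrolysis of the acetonide, which the silyl ether, the 4-methoxybenzyl ether and all stereocentres should survive.

Step 13
Reactants: 20 triol
Product: 21 ring A triacetate (acetates at C2, C13, C14)
Conditions: Ac2O, DMAP, pyridine, rt
Reagents that add atoms: acetic anhydride, CC(=O)OC(C)=O
Why: DMAP-catalysed acetylation installs three of the four acetates of the target with retention at every carbinol centre.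

Step 14
Reactants: 22 (R)-2,3-O-isopropylideneglyceraldehyde
Product: 23 (S)-4-ethynyl-2,2-dimethyl-1,3-dioxolane
Conditions: dimethyl (1-diazo-2-oxopropyl)phosphonate, K2CO3, MeOH, 0 °C to rt
Reagents that add atoms: dimethyl (1-diazo-2-oxopropyl)phosphonate, CC(=O)C(=[N+]=[N-])P(=O)(OC)OC
Why: Seyferth–Gilbert homologation in its Ohira–Bestmann form turns the aldehyde into the alkyne (C6≡C5) under mild base and keeps the C7 centre taken from the chiral pool.

Step 15
Reactants: 23 terminal alkyne
Product: 25 3-[(4S)-2,2-dimethyl-1,3-dioxolan-4-yl]prop-2-yn-1-ol, via lithium acetylide 24 (not isolated)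
Conditions: n-BuLi, THF, −78 °C; (CH2O)n, −78 °C to rt
Reagents that add atoms: formaldehyde (as paraformaldehyde), C=O
Why: Acetylide addition to formaldehyde adds C16 as a primary propargylic alcohol without touching C7.

Step 16
Reactants: 25 propargylic alcohol
Product: 26 C16 4-methoxybenzyl ether
Conditions: NaH, 4-methoxybenzyl chloride, Bu4NI (cat.), THF/DMF, 0 °C to rt
Reagents that add atoms: 4-methoxybenzyl chloride, COc1ccc(CCl)cc1
Why: Williamson etherification protects the hydroxyl that later becomes the chloride and leaves C7 untouched.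

Step 17
Reactants: 26 alkynyl dioxolane
Product: 27 (S)-5-(4-methoxybenzyloxy)pent-3-yne-1,2-diol
Conditions: AcOH/H2O (4:1), 40 °C
Reagents that add atoms: none
Why: Acetal hydrolysis frees the C7 hydroxyl needed to direct the next step, with no change at C7.

Step 18
Reactants: 27 alkynediol
Product: 29 (2S,3Z)-4-iodo-5-(4-methoxybenzyloxy)pent-3-ene-1,2-diol, via alkenylalanate 28 (not isolated)
Conditions: NaAlH2(OCH2CH2OMe)2, THF, 0 °C to rt; I2, THF, −78 °C
Reagents that add atoms: iodine, II
Why: Hydroxyl-directed trans-hydroalumination of the propargylic alcohol delivers hydride to C6 and aluminium to C5 in a five-membered alanate, and iodinolysis with retention gives the iodoalkene with C16 trans to C7.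

Step 19
Reactants: 29 iodoalkene diol
Product: 30 (2S,3Z)-2-hydroxy-4-iodo-5-(4-methoxybenzyloxy)pent-3-enoic acid
Conditions: TEMPO (cat.), NaOCl (cat.), NaClO2, MeCN/phosphate buffer (pH 6.7), 35 °C
Reagents that add atoms: sodium chlorite, [Na+].[O-]Cl=O
Why: Oxoammonium/chlorite oxidation is selective for the primary hydroxyl and turns C8 into the carboxyl carbon while the secondary allylic C7 carbinol is kept.

Step 20
Reactants: 30 α-hydroxy acid
Product: 31 4-methoxybenzyl ester of 30
Conditions: 4-methoxybenzyl chloride, KHCO3, DMF, rt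
Reagents that add atoms: 4-methoxybenzyl chloride, COc1ccc(CCl)cc1
Why: Carboxylate O-alkylation under weak base introduces the group that becomes the C8 oxygen substituent and does not epimerise C7.

Step 21
Reactants: 31 α-hydroxy ester
Product: 32 O-(2-bromopropanoyl) ester (mixture at the CHBr carbon)
Conditions: 2-bromopropanoyl bromide, pyridine, CH2Cl2, 0 °C
Reagents that add atoms: 2-bromopropanoyl bromide, CC(Br)C(Br)=O
Why: O-acylation of the C7 hydroxyl brings in C17, C18 and C19 with retention at C7.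

Step 22
Reactants: 32 bromo ester
Product: 35 (S)-5-[(Z)-2-iodo-3-(4-methoxybenzyloxy)prop-1-enyl]-4-(4-methoxybenzyloxy)-3-methylfuran-2(5H)-one, via phosphonium bromide 33 (not isolated), via phosphorus ylide 34 (not isolated)
Conditions: PPh3, MeCN, 50 °C; Et3N, toluene, 110 °C
Reagents that add atoms: none
Why: Phosphonium salt formation, deprotonation and intramolecular Wittig olefination of the ester carbonyl close the tetronate ring (C8=C17) without strong base, so C7 keeps its configuration and the ester alkoxy group becomes the C8 ether.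

Step 23
Reactants: 21 ring A triacetate; 35 iodo-tetronate
Product: 37 coupled seco compound (C4–C5 bond), via alkylborane 36 (not isolated)
Conditions: (c-C6H11)2BH (from BH3·SMe2 and cyclohexene), THF, 0 °C to rt; 35, PdCl2(dppf) (5 mol %), AsPh3, Cs2CO3, DMF/H2O, rt
Reagents that add atoms: none
Why: The hindered dialkylborane hydroborates the monosubstituted C3=C4 alkene faster than the flanked exocyclic C11=C20 alkene, and the B-alkyl Suzuki–Miyaura coupling proceeds with retention of the iodoalkene geometry, so C4 ends up cis to C7.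

Step 24
Reactants: 37 C9 silyl ether
Product: 38 C9 primary alcohol
Conditions: HF·pyridine, pyridine, THF, rt
Reagents that add atoms: none
Why: Fluoride-mediated desilylation removes the only silyl group while acetates, 4-methoxybenzyl ethers and the tetronate are stable to buffered HF.

Step 25
Reactants: 38 alcohol
Product: 39 C9 aldehyde
Conditions: Dess–Martin periodinane, NaHCO3, CH2Cl2, 0 °C
Reagents that add atoms: none
Why: Buffered Dess–Martin oxidation gives the β,γ-unsaturated aldehyde under neutral conditions, which should avoid epimerisation at C10 and migration of the C11=C20 bond if the crude product is used at once.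

Step 26
Reactants: 39 tetronate aldehyde
Product: 40 macrocyclic 8-(4-methoxybenzyloxy)-9-hydroxy lactone
Conditions: SmI2 (3 equiv), MeOH (4 equiv), THF, 0 °C, slow addition of 39 to 0.002 M
Reagents that add atoms: none
Why: Proposed new method: single-electron reduction of the C9 aldehyde by SmI2 gives a samarium ketyl that adds 10-exo-trig to C8, the oxygen-bearing β-carbon of the tetronate, and the resulting C17 radical is reduced to a trivalent samarium enolate that methanol protonates, so the ten-membered ring, the C8–C9 bond and the C8, C9 and C17 centres arise together. The closest known reaction type is the SmI2-induced reductive cyclisation of aldehydes onto β-alkoxyacrylates (six- and seven-membered cyclic ethers, fully substituted β-carbons included), together with SmI2 ketyl–olefin closures of eight-membered carbocycles; new here are the cyclic α-methylated acceptor and the ten-membered ring. C8 should be attacked on the lactone face opposite the C6 substituent of C7, because only this trans ring fusion allows a staggered C7–C8 torsion in the ten-membered ring. C9 is expected to be set by a chelate of trivalent samarium between the ketyl oxygen and the C8 ether oxygen with C10 turned away from the lactone, and C17 by proton delivery from samarium-bound methanol on the C9 side, anti to the 4-methoxybenzyloxy group. The step needs cyclisation to outrun reduction of the ketyl to alcohol 38 and pinacol dimerisation, which slow addition at high dilution, the single reducible carbonyl group, the cis C5=C6 alkene and the trans-diequatorial C2/C9 branches of ring A are meant to secure.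

Step 27
Reactants: 40 C9 alcohol
Product: 41 C9 acetate
Conditions: Ac2O, DMAP, Et3N, CH2Cl2, rt
Reagents that add atoms: acetic anhydride, CC(=O)OC(C)=O
Why: DMAP-catalysed acetylation of the only free hydroxyl installs the fourth acetate with retention at C9.

Step 28
Reactants: 41 tris(4-methoxybenzyl) ether
Product: 42 8,12,16-triol
Conditions: DDQ, CH2Cl2/pH 7 buffer, 0 °C to rt
Reagents that add atoms: none
Why: Oxidative cleavage of all three 4-methoxybenzyl ethers by DDQ under buffered conditions frees exactly the hydroxyls that are free (C8, C12) or become chloride (C16), without touching acetates, lactone or alkenes.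

Step 29
Reactants: 42 triol
Product: 44 C16 allylic chloride, via allylic mesylate 43 (not isolated)
Conditions: MsCl, 2,4,6-collidine, LiCl, DMF, 0 °C
Reagents that add atoms: lithium chloride, [Li+].[Cl-]
Why: Collington–Meyers chlorination, in which only the primary allylic hydroxyl is mesylated at 0 °C and chloride displaces it by SN2, while the hindered secondary C12 and tertiary C8 hydroxyls stay free.

Step 30
Reactants: 44 allylic chloride
Product: 45 CNP0330408.1
Conditions: VO(acac)2 (5 mol %), t-BuOOH, CH2Cl2, 0 °C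
Reagents that add atoms: tert-butyl hydroperoxide, CC(C)(C)OO
Why: Hydroxyl-directed vanadium-catalysed epoxidation, in which the axial C12 hydroxyl delivers oxygen to the face of the C11=C20 bond on which it lies (giving the (11R)-spiro-epoxide), while the C5=C6 bond is deactivated by its allylic chloride and lactone oxygen.

**Compound list**

1 | (tert-butyldiphenylsilyloxy)acetaldehyde | O=CCO[Si](c1ccccc1)(c1ccccc1)C(C)(C)C | starting material
2 | 2-(triphenylphosphoranylidene)propanal | CC(C=O)=P(c1ccccc1)(c1ccccc1)c1ccccc1 | starting material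
3 | (E)-4-(tert-butyldiphenylsilyloxy)-2-methylbut-2-enal | O=C/C(C)=C/CO[Si](c1ccccc1)(c1ccccc1)C(C)(C)C | intermediate
4 | (E)-3-(tert-butyldimethylsilyloxy)-N,N-dimethylbuta-1,3-dien-1-amine | CN(C)/C=C/C(=C)O[Si](C)(C)C(C)(C)C | starting material
5 | endo cycloadduct aldehyde (CHO cis to NMe2, trans to the C9 branch) | CN(C)[C@H]1C=C(O[Si](C)(C)C(C)(C)C)C[C@H](CO[Si](c2ccccc2)(c2ccccc2)C(C)(C)C)[C@@]1(C)C=O | intermediate
6 | amino alcohol from reduction of 5 | CN(C)[C@H]1C=C(O[Si](C)(C)C(C)(C)C)C[C@H](CO[Si](c2ccccc2)(c2ccccc2)C(C)(C)C)[C@@]1(C)CO | intermediate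
7 | (4S,5S)-5-[(tert-butyldiphenylsilyloxy)methyl]-4-(hydroxymethyl)-4-methylcyclohex-2-en-1-one | O=C1C=C[C@](C)(CO)[C@@H](CO[Si](c2ccccc2)(c2ccccc2)C(C)(C)C)C1 | intermediate
8 | C2 tert-butyldimethylsilyl ether of 7 | O=C1C=C[C@](C)(CO[Si](C)(C)C(C)(C)C)[C@@H](CO[Si](c2ccccc2)(c2ccccc2)C(C)(C)C)C1 | intermediate
9 | cis-13,14-diol C12-ketone (hydroxyls cis to the C2 branch) | O[C@H]1C(=O)C[C@H](CO[Si](c2ccccc2)(c2ccccc2)C(C)(C)C)[C@@](C)(CO[Si](C)(C)C(C)(C)C)[C@H]1O | intermediate
10 | 13,14-acetonide C12-ketone | CC1(C)O[C@H]2C(=O)C[C@H](CO[Si](c3ccccc3)(c3ccccc3)C(C)(C)C)[C@@](C)(CO[Si](C)(C)C(C)(C)C)[C@H]2O1 | intermediate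
11 | lithium enolate of 10 (C11=C12) | CC1(C)O[C@H]2C(O[Li])=C[C@H](CO[Si](c3ccccc3)(c3ccccc3)C(C)(C)C)[C@@](C)(CO[Si](C)(C)C(C)(C)C)[C@H]2O1 | intermediate
12 | C11 (dimethylamino)methyl ketone (Mannich base, aminomethyl trans to the C9 branch) | CC1(C)O[C@H]2C(=O)[C@@H](CN(C)C)[C@H](CO[Si](c3ccccc3)(c3ccccc3)C(C)(C)C)[C@@](C)(CO[Si](C)(C)C(C)(C)C)[C@H]2O1 | intermediate
13 | trimethylammonium iodide of 12 | CC1(C)O[C@H]2C(=O)[C@@H](C[N+](C)(C)C)[C@H](CO[Si](c3ccccc3)(c3ccccc3)C(C)(C)C)[C@@](C)(CO[Si](C)(C)C(C)(C)C)[C@H]2O1.[I-] | intermediate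
14 | C11-methylene C12-ketone | CC1(C)O[C@H]2C(=O)C(=C)[C@H](CO[Si](c3ccccc3)(c3ccccc3)C(C)(C)C)[C@@](C)(CO[Si](C)(C)C(C)(C)C)[C@H]2O1 | intermediate
15 | C12 allylic alcohol, hydroxyl cis to the acetonide | CC1(C)O[C@H]2[C@@H](O)C(=C)[C@H](CO[Si](c3ccccc3)(c3ccccc3)C(C)(C)C)[C@@](C)(CO[Si](C)(C)C(C)(C)C)[C@H]2O1 | intermediate
16 | C12 4-methoxybenzyl ether | CC1(C)O[C@H]2[C@@H](OCc3ccc(OC)cc3)C(=C)[C@H](CO[Si](c3ccccc3)(c3ccccc3)C(C)(C)C)[C@@](C)(CO[Si](C)(C)C(C)(C)C)[C@H]2O1 | intermediate
17 | C2 primary alcohol | CC1(C)O[C@H]2[C@@H](OCc3ccc(OC)cc3)C(=C)[C@H](CO[Si](c3ccccc3)(c3ccccc3)C(C)(C)C)[C@@](C)(CO)[C@H]2O1 | intermediate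
18 | C2 aldehyde | CC1(C)O[C@H]2[C@@H](OCc3ccc(OC)cc3)C(=C)[C@H](CO[Si](c3ccccc3)(c3ccccc3)C(C)(C)C)[C@@](C)(C=O)[C@H]2O1 | intermediate
19 | (2S)-vinyl carbinol | CC1(C)O[C@H]2[C@@H](OCc3ccc(OC)cc3)C(=C)[C@H](CO[Si](c3ccccc3)(c3ccccc3)C(C)(C)C)[C@@](C)([C@@H](O)C=C)[C@H]2O1 | intermediate
20 | 2,13,14-triol | O[C@H]1[C@@H](OCc2ccc(OC)cc2)C(=C)[C@H](CO[Si](c2ccccc2)(c2ccccc2)C(C)(C)C)[C@@](C)([C@@H](O)C=C)[C@H]1O | intermediate
21 | ring A triacetate (2,13,14-triacetate, C12 ether, C9 silyl ether, C3=C4 vinyl) | CC(=O)O[C@H]1[C@@H](OCc2ccc(OC)cc2)C(=C)[C@H](CO[Si](c2ccccc2)(c2ccccc2)C(C)(C)C)[C@@](C)([C@@H](OC(C)=O)C=C)[C@H]1OC(C)=O | intermediate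
22 | (R)-2,3-O-isopropylideneglyceraldehyde | O=C[C@H]1COC(C)(C)O1 | starting material
23 | (S)-4-ethynyl-2,2-dimethyl-1,3-dioxolane | C#C[C@H]1COC(C)(C)O1 | intermediate
24 | lithium acetylide of 23 | [Li]C#C[C@H]1COC(C)(C)O1 | intermediate
25 | 3-[(4S)-2,2-dimethyl-1,3-dioxolan-4-yl]prop-2-yn-1-ol | OCC#C[C@H]1COC(C)(C)O1 | intermediate
26 | 4-methoxybenzyl ether of 25 | COc1ccc(COCC#C[C@H]2COC(C)(C)O2)cc1 | intermediate
27 | (S)-5-(4-methoxybenzyloxy)pent-3-yne-1,2-diol | COc1ccc(COCC#C[C@H](O)CO)cc1 | intermediate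
28 | cyclic alkenylalanate (aluminium on C5, bound to the C7 oxygen) | [Na+].[Na+].COCCO[Al-]1(OCCOC)O[C@H](C[O-])C=C1COCc1ccc(OC)cc1 | intermediate
29 | (2S,3Z)-4-iodo-5-(4-methoxybenzyloxy)pent-3-ene-1,2-diol | COc1ccc(COC/C(I)=C/[C@H](O)CO)cc1 | intermediate
30 | (2S,3Z)-2-hydroxy-4-iodo-5-(4-methoxybenzyloxy)pent-3-enoic acid | COc1ccc(COC/C(I)=C/[C@H](O)C(O)=O)cc1 | intermediate
31 | 4-methoxybenzyl ester of 30 | COc1ccc(COC/C(I)=C/[C@H](O)C(=O)OCc2ccc(OC)cc2)cc1 | intermediate
32 | O-(2-bromopropanoyl) derivative of 31 | COc1ccc(COC/C(I)=C/[C@H](OC(=O)C(C)Br)C(=O)OCc2ccc(OC)cc2)cc1 | intermediate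
33 | phosphonium bromide from 32 | COc1ccc(COC/C(I)=C/[C@H](OC(=O)C(C)[P+](c2ccccc2)(c2ccccc2)c2ccccc2)C(=O)OCc2ccc(OC)cc2)cc1.[Br-] | intermediate
34 | phosphorus ylide from 33 | COc1ccc(COC/C(I)=C/[C@H](OC(=O)C(C)=P(c2ccccc2)(c2ccccc2)c2ccccc2)C(=O)OCc2ccc(OC)cc2)cc1 | intermediate
35 | (S)-5-[(Z)-2-iodo-3-(4-methoxybenzyloxy)prop-1-enyl]-4-(4-methoxybenzyloxy)-3-methylfuran-2(5H)-one | COc1ccc(COC/C(I)=C/[C@@H]2OC(=O)C(C)=C2OCc2ccc(OC)cc2)cc1 | intermediate
36 | C4 dicyclohexylborane from 21 | CC(=O)O[C@H]1[C@@H](OCc2ccc(OC)cc2)C(=C)[C@H](CO[Si](c2ccccc2)(c2ccccc2)C(C)(C)C)[C@@](C)([C@@H](OC(C)=O)CCB(C2CCCCC2)C2CCCCC2)[C@H]1OC(C)=O | intermediate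
37 | coupled seco compound, C9 silyl ether | CC(=O)O[C@H]1[C@@H](OCc2ccc(OC)cc2)C(=C)[C@H](CO[Si](c2ccccc2)(c2ccccc2)C(C)(C)C)[C@@](C)([C@@H](OC(C)=O)CC/C(COCc2ccc(OC)cc2)=C\[C@@H]2OC(=O)C(C)=C2OCc2ccc(OC)cc2)[C@H]1OC(C)=O | intermediate
38 | seco C9 alcohol | CC(=O)O[C@H]1[C@@H](OCc2ccc(OC)cc2)C(=C)[C@H](CO)[C@@](C)([C@@H](OC(C)=O)CC/C(COCc2ccc(OC)cc2)=C\[C@@H]2OC(=O)C(C)=C2OCc2ccc(OC)cc2)[C@H]1OC(C)=O | intermediate
39 | seco C9 aldehyde | CC(=O)O[C@H]1[C@@H](OCc2ccc(OC)cc2)C(=C)[C@H](C=O)[C@@](C)([C@@H](OC(C)=O)CC/C(COCc2ccc(OC)cc2)=C\[C@@H]2OC(=O)C(C)=C2OCc2ccc(OC)cc2)[C@H]1OC(C)=O | intermediate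
40 | macrocycle: 9-hydroxy, 8-(4-methoxybenzyloxy), configuration at C7, C8, C9, C17 as in the target | CC(=O)O[C@H]1[C@@H](OCc4ccc(OC)cc4)C(=C)[C@@H]2[C@H](O)[C@@]3(OCc4ccc(OC)cc4)[C@H](/C=C(/COCc4ccc(OC)cc4)CC[C@H](OC(C)=O)[C@@]2(C)[C@H]1OC(C)=O)OC(=O)[C@@H]3C | intermediate
41 | C9 acetate of 40 | CC(=O)O[C@H]1[C@@H](OCc4ccc(OC)cc4)C(=C)[C@@H]2[C@H](OC(C)=O)[C@@]3(OCc4ccc(OC)cc4)[C@H](/C=C(/COCc4ccc(OC)cc4)CC[C@H](OC(C)=O)[C@@]2(C)[C@H]1OC(C)=O)OC(=O)[C@@H]3C | intermediate
42 | 8,12,16-triol | CC(=O)O[C@H]1[C@@H](O)C(=C)[C@@H]2[C@H](OC(C)=O)[C@@]3(O)[C@H](/C=C(/CO)CC[C@H](OC(C)=O)[C@@]2(C)[C@H]1OC(C)=O)OC(=O)[C@@H]3C | intermediate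
43 | C16 mesylate | CC(=O)O[C@H]1[C@@H](O)C(=C)[C@@H]2[C@H](OC(C)=O)[C@@]3(O)[C@H](/C=C(/COS(C)(=O)=O)CC[C@H](OC(C)=O)[C@@]2(C)[C@H]1OC(C)=O)OC(=O)[C@@H]3C | intermediate
44 | C16 chloride with C11=C20 methylene | CC(=O)O[C@H]1[C@@H](O)C(=C)[C@@H]2[C@H](OC(C)=O)[C@@]3(O)[C@H](/C=C(/CCl)CC[C@H](OC(C)=O)[C@@]2(C)[C@H]1OC(C)=O)OC(=O)[C@@H]3C | intermediate
45 | CNP0330408.1 | CC(=O)O[C@H]1[C@@H](O)[C@]2(CO2)[C@@H]2[C@H](OC(C)=O)[C@@]3(O)[C@H](/C=C(/CCl)CC[C@H](OC(C)=O)[C@@]2(C)[C@H]1OC(C)=O)OC(=O)[C@@H]3C | target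

**Totals and risks**

Total step count: 30. Longest linear sequence: 21 steps (steps 1–13, then 23–30); the tetronate branch (steps 14–22) joins at step 23.

Steps most likely to fail:

1. Step 26. The ten-membered radical closure onto a tetrasubstituted, electron-rich acceptor may be slower than reduction of the ketyl back to alcohol 38 or intermolecular pinacol coupling, and face selectivity at C9 may be poor. The fallback closes the same bond by known chemistry. It sets out from alcohol 38. Dilute CF3CO2H with anisole in CH2Cl2 at 0 °C cleaves only the vinylogous 4-methoxybenzyl ester to give the tetronic acid F1. N-Phenyltriflimide and Et3N convert it into the enol triflate F2, and Dess–Martin oxidation gives the triflate aldehyde F3. A Nozaki–Hiyama–Kishi reaction (NiCl2 cat., CrCl2, DMSO/THF, high dilution) closes C8–C9 to the macrocyclic butenolide alcohol F4. Acetylation gives the butenolide acetate F5, and nucleophilic epoxidation (t-BuOOH, DBU) gives the 8,17-epoxy lactone F6. SmI2/MeOH opens the α,β-epoxy lactone at C17 to the 8-hydroxy lactone F7. DDQ then removes the two remaining 4-methoxybenzyl ethers, and the route is rejoined at triol 42.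

2. Step 2. The trisubstituted enal may react too slowly for the diol catalyst to outpace the uncatalysed cycloaddition, which would erode the enantioselectivity. The fallback is resolution instead of catalysis. It sets out from enal 3 and diene 4. The uncatalysed cycloaddition in toluene at rt, followed by LiAlH4 and dilute HCl as in step 2, gives 7 as the racemate, that is together with the enantiomeric enone F10, which arises through the enantiomeric cycloadduct F8 and the enantiomeric amino alcohol F9. The enantiomers are separated by preparative chromatography on a chiral stationary phase, and 7 re-enters at step 3.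

3. Step 11. Competition between the chelated and the open transition state may give poor facial selectivity at C2. The fallback replaces substrate control by reagent control. It sets out from 19 as its mixture with the C2 epimer. Dess–Martin oxidation gives the vinyl ketone F11, and Corey–Bakshi–Shibata reduction with (R)-2-methyl-CBS-oxazaborolidine and BH3·SMe2 in toluene at −40 °C (quaternary C1 as the large group, vinyl as the small one) returns (2S)-19.

**Further compounds**

F1 | step 26 | tetronic acid (C8 enol free, C9 alcohol) | CC(=O)O[C@H]1[C@@H](OCc2ccc(OC)cc2)C(=C)[C@H](CO)[C@@](C)([C@@H](OC(C)=O)CC/C(COCc2ccc(OC)cc2)=C\[C@@H]2OC(=O)C(C)=C2O)[C@H]1OC(C)=O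
F2 | step 26 | C8 enol triflate, C9 alcohol | CC(=O)O[C@H]1[C@@H](OCc2ccc(OC)cc2)C(=C)[C@H](CO)[C@@](C)([C@@H](OC(C)=O)CC/C(COCc2ccc(OC)cc2)=C\[C@@H]2OC(=O)C(C)=C2OS(=O)(=O)C(F)(F)F)[C@H]1OC(C)=O
F3 | step 26 | C8 enol triflate, C9 aldehyde | CC(=O)O[C@H]1[C@@H](OCc2ccc(OC)cc2)C(=C)[C@H](C=O)[C@@](C)([C@@H](OC(C)=O)CC/C(COCc2ccc(OC)cc2)=C\[C@@H]2OC(=O)C(C)=C2OS(=O)(=O)C(F)(F)F)[C@H]1OC(C)=O
F4 | step 26 | macrocyclic 8(17)-butenolide, C9 alcohol | CC(=O)O[C@H]1[C@@H](OCc4ccc(OC)cc4)C(=C)[C@@H]2[C@H](O)C3=C(C)C(=O)O[C@H]3/C=C(/COCc4ccc(OC)cc4)CC[C@H](OC(C)=O)[C@@]2(C)[C@H]1OC(C)=O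
F5 | step 26 | macrocyclic 8(17)-butenolide, C9 acetate | CC(=O)O[C@H]1[C@@H](OCc4ccc(OC)cc4)C(=C)[C@@H]2[C@H](OC(C)=O)C3=C(C)C(=O)O[C@H]3/C=C(/COCc4ccc(OC)cc4)CC[C@H](OC(C)=O)[C@@]2(C)[C@H]1OC(C)=O
F6 | step 26 | 8,17-epoxy lactone (epoxide oxygen on the face of the C6 substituent) | CC(=O)O[C@H]1[C@@H](OCc5ccc(OC)cc5)C(=C)[C@@H]2[C@H](OC(C)=O)[C@]3(O4)[C@]4(C)C(=O)O[C@H]3/C=C(/COCc5ccc(OC)cc5)CC[C@H](OC(C)=O)[C@@]2(C)[C@H]1OC(C)=O
F7 | step 26 | 8-hydroxy lactone with C12 and C16 4-methoxybenzyl ethers | CC(=O)O[C@H]1[C@@H](OCc4ccc(OC)cc4)C(=C)[C@@H]2[C@H](OC(C)=O)[C@@]3(O)[C@H](/C=C(/COCc4ccc(OC)cc4)CC[C@H](OC(C)=O)[C@@]2(C)[C@H]1OC(C)=O)OC(=O)[C@@H]3C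
F8 | step 2 | enantiomer of cycloadduct aldehyde 5 | CN(C)[C@@H]1C=C(O[Si](C)(C)C(C)(C)C)C[C@@H](CO[Si](c2ccccc2)(c2ccccc2)C(C)(C)C)[C@]1(C)C=O
F9 | step 2 | enantiomer of amino alcohol 6 | CN(C)[C@@H]1C=C(O[Si](C)(C)C(C)(C)C)C[C@@H](CO[Si](c2ccccc2)(c2ccccc2)C(C)(C)C)[C@]1(C)CO
F10 | step 2 | (4R,5R)-enantiomer of enone 7 | O=C1C=C[C@@](C)(CO)[C@H](CO[Si](c2ccccc2)(c2ccccc2)C(C)(C)C)C1
F11 | step 11 | C2 vinyl ketone | CC1(C)O[C@H]2[C@@H](OCc3ccc(OC)cc3)C(=C)[C@H](CO[Si](c3ccccc3)(c3ccccc3)C(C)(C)C)[C@@](C)(C(=O)C=C)[C@H]2O1
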